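(The constants used here come from no measurement; the flask was simulated.)

Every second end group charged stands unreacted, in a link or in decomposed reagent, so one balance gives the chain length.

    first end groups + second end groups ⇌ links + released group (K1 = 250, k1 = 1800 M⁻¹ s⁻¹)
    released group → by-product carried off (k2 = 0.696 s⁻¹)
    second end groups → decomposed reagent (k3 = 0.328 s⁻¹)

in all of them: second end groups 1.05 equiv; time 10 s

|  | first end groups |
|---|---|
| Monday's | 0.50 mM |
| Friday's | 1.5 mM |

- which of the two ends with the longer chains by the average number of monomer units in a chain (unreacted monomers counted as chains of one) ("neither" if they lie within 10%) (Monday's / Friday's / neither)
- average number of monomer units in a chain (unreacted monomers counted as chains of one) at the end, Monday's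
- average number of monomer units in a chain (unreacted monomers counted as chains of one) at the end, Friday's

- each molecule carries two end groups: a chain counts once for every two ends that are left, dead ends included; the units are half of the end groups of the two monomers charged
- run time (Monday's): 10 s

We reckon in fractions of the first end groups charged: r is the second end groups charged (1.05 in both flasks), x the part linked, a = 1 − x the part left. In Friday's flask, with its whole charge linked, a released group returns at 0.0108 s⁻¹ at most, far slower than the 0.696 s⁻¹ at which it is carried off, and Monday's charge is smaller, so we drop the way back in both flasks. Decomposition alone leaves 3.76% of the second end groups after 10 s, so we run the balance to their end.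

The two losses of second end groups compare through the break-even level k3/k1 = 0.182 mM, the concentration of first end groups at which linking and decomposition take them equally fast. Dividing it by the first end groups charged gives λ: 0.364 for Monday's, 0.121 for Friday's. Integrating the balance gives r = x − λ ln a. One Newton step from a = λ gives a ≈ (1 − r + λ − λ ln λ)/2: 34.1% for Monday's, 16.4% for Friday's. Each link removes 2 of the 1 + r ends, so our lengths are 2.80 for Monday's and 5.43 for Friday's.

The forecast says Friday's, with 2.79 and 5.25, the second below ours, holding that decomposition “competes with linking much less at the higher concentration”.

The simulation gives Friday's, with 2.79 for Monday's and 5.25 for Friday's, so our Friday's length stands 0.180 high. Second end groups, the limiting reagent despite their excess, stand after 10.0 s at 0.10% of their charge on Monday's and 0.019% on Friday's.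

Now take Friday's flask with 0.260 equiv of second end groups. The first end groups charged are unchanged, so λ stays 0.121. Taking −ln a as roughly x, we get x ≈ r/(1 + λ) = 23.2% and a length of about 1.58. That flask ends with second end groups at 0% of their charge, links at 22.8% of the first end groups charged and a length of 1.57.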